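**Plan**
Cuts: C12–C13 (B-alkyl Suzuki coupling of the butenolide), C11=C12 (methylenation) and C9–OH (enolate oxidation) lead back to a drimane-type 11-aldehyde. C5–C10 and C8–C9 are then cut together, and the open chain is cut at C10–C20/C9–C11, C6–C7, C5=C6 and C3–C4.
Enabling feature: in ring B (C5–C6–C7–C8–C9–C10) the bonds C5–C10 and C8–C9 stand 1,4 to each other, so ring B is the [4+2] adduct of a C5=C6–C7=C8 diene and a C9=C10 dienophile. C1–C4 of ring A is a ready four-carbon tether, and C11, next to the C9 carbinol, can be a formyl group that activates the dienophile.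
Forward: the chain C11–C9–C10–C1–C2–C3–C4–C5–C6–C7–C8–C17 is grown linearly from pent-4-yn-1-ol, and one intramolecular Diels–Alder reaction closes rings A and B together. The helper alkene C6=C7 and the benzyl group leave in one hydrogenation, and C12–C16 come last.
Stereochemistry: C3 comes from a valine-derived oxazaborolidinone aldol. C5, C8, C9 and C10 come from olefin geometry (E enal; 5E,7Z diene, Z being required because C4 and C17 are trans across ring B), the endo mode and an equatorial C3–OBn group in the chair tether. The 9α-OH comes from α-face oxidation of the C9=C11 enolate, opposite the axial C10 methyl.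

Key step: step 9

Remark: labdane numbering (C1–C20) is used for all compounds, open-chain ones included. The D-valine-derived promoter is taken to be the enantiomer that gives the 3S aldol, its antipode being equally available.

**Step 1**
Reactants: 1 pent-4-yn-1-ol
Product: 2 pent-4-ynal
Conditions: TEMPO (cat.), PhI(OAc)2, CH2Cl2, rt
Reagents that add atoms: none
Why: The oxoammonium (TEMPO) oxidation of a primary alcohol stops at the aldehyde and leaves the terminal alkyne untouched.

**Step 2**
Reactants: 2 pent-4-ynal; 3 1-methoxy-2-methyl-1-(trimethylsilyloxy)prop-1-ene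
Product: 4 methyl (3S)-3-hydroxy-2,2-dimethylhept-6-ynoate
Conditions: N-tosyl-D-valine, BH3·THF, CH2Cl2, 0 °C to rt; then 2 and 3, −78 °C; pH 7 buffer
Reagents that add atoms: none
Why: In this Kiyooka-type asymmetric Mukaiyama aldol reaction the oxazaborolidinone binds the aldehyde and shields one face, so the ketene acetal should attack the face that gives the 3S carbinol next to the future C4 gem-dimethyl carbon.

**Step 3**
Reactants: 4 methyl (3S)-3-hydroxy-2,2-dimethylhept-6-ynoate
Product: 5 methyl (3S)-3-(benzyloxy)-2,2-dimethylhept-6-ynoate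
Conditions: BnOC(=NH)CCl3, TfOH (cat.), CH2Cl2/cyclohexane, 0 °C to rt
Reagents that add atoms: benzyl 2,2,2-trichloroacetimidate, N=C(OCc1ccccc1)C(Cl)(Cl)Cl
Why: Acid-catalysed O-benzylation with the trichloroacetimidate avoids the basic conditions that would cause retro-aldol cleavage of the β-hydroxy ester, and it does not touch C3.

**Step 4**
Reactants: 5 methyl (3S)-3-(benzyloxy)-2,2-dimethylhept-6-ynoate
Product: 6 (3S)-3-(benzyloxy)-2,2-dimethylhept-6-ynal
Conditions: i-Bu2AlH, CH2Cl2, −78 °C; aq. potassium sodium tartrate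
Reagents that add atoms: none
Why: In this partial ester reduction the aluminium hemiacetal of the α-quaternary ester persists at −78 °C and collapses to the non-enolisable C5 aldehyde only on work-up.

**Step 5**
Reactants: 6 (3S)-3-(benzyloxy)-2,2-dimethylhept-6-ynal
Product: 7 benzyl (1E,4S)-1-iodo-3,3-dimethyloct-1-en-7-yn-4-yl ether
Conditions: CrCl2, CHI3, THF, 0 °C to rt
Reagents that add atoms: iodoform, IC(I)I
Why: In the Takai–Utimoto olefination the gem-dichromium reagent converts the α-branched aldehyde into the E vinyl iodide (C5=C6), and divalent chromium tolerates the alkyne and the benzyl ether.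

**Step 6**
Reactants: 7 benzyl (1E,4S)-1-iodo-3,3-dimethyloct-1-en-7-yn-4-yl ether; 8 (Z)-prop-1-en-1-ylboronic acid
Product: 9 (5S,7E,9Z)-5-(benzyloxy)-6,6-dimethylundeca-7,9-dien-1-yne
Conditions: Pd(PPh3)4 (cat.), K3PO4, THF/H2O, rt to 40 °C
Reagents that add atoms: none
Why: The alkenyl–alkenyl Suzuki–Miyaura coupling proceeds with retention in both partners, so the E iodide and the Z boronic acid should give the 5E,7Z diene (labdane numbering) as one geometrical isomer.

**Step 7**
Reactants: 9 (5S,7E,9Z)-5-(benzyloxy)-6,6-dimethylundeca-7,9-dien-1-yne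
Product: 12 (2E,6S,8E,10Z)-6-(benzyloxy)-3,7,7-trimethyldodeca-2,8,10-trien-1-ol, via (E)-alkenyldimethylalane 10 (not isolated), via lithium butyl(alkenyl)dimethylalanate 11 (not isolated)
Conditions: Me3Al, Cp2ZrCl2 (cat.), CH2Cl2, 0 °C to rt; evaporate; n-BuLi, hexane/THF, 0 °C; (CH2O)n, rt
Reagents that add atoms: trimethylaluminium, C[Al](C)C; n-butyllithium (stays only in 11), [Li]CCCC; formaldehyde from paraformaldehyde, C=O
Why: The Negishi zirconium-catalysed carboalumination adds methyl (C20) to C10 and aluminium to C9 in a syn fashion across the terminal alkyne only, and the alanate is hydroxymethylated with retention, which fixes the E trisubstituted C9=C10 alkene.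

**Step 8**
Reactants: 12 (2E,6S,8E,10Z)-6-(benzyloxy)-3,7,7-trimethyldodeca-2,8,10-trien-1-ol
Product: 13 (2E,6S,8E,10Z)-6-(benzyloxy)-3,7,7-trimethyldodeca-2,8,10-trienal
Conditions: MnO2, CH2Cl2, rt
Reagents that add atoms: none
Why: The allylic oxidation with MnO2 is neutral and heterogeneous, so the E enal should form without disturbing the acid-sensitive Z-terminated diene.

**Step 9**
Reactants: 13 (2E,6S,8E,10Z)-6-(benzyloxy)-3,7,7-trimethyldodeca-2,8,10-trienal
Product: 14 3β-benzyloxy-8βH,9αH-drim-6-en-11-al (trans-octalin; 5α-H, 10β-CH3, 8α-CH3, 9β-CHO)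
Conditions: Me2AlCl (2 equiv), CH2Cl2, −78 to −20 °C
Reagents that add atoms: none
Why: Me2AlCl binds the formyl oxygen and lowers the LUMO of C9=C10, and the C5=C6–C7=C8 diene adds to it in a concerted, asynchronous, suprafacial [4+2] event that forms C5–C10 and C8–C9 together and leaves the C6=C7 alkene. The closest known reaction type is the alkylaluminium-chloride-promoted type 1 intramolecular Diels–Alder reaction of 2,8,10-undecatrienals, which gives trans-fused octalins through the endo mode. Ring A closes in the fused mode through a chair-like six-membered array of the tether C1–C4 (the tether joins diene terminus C5 to dienophile carbon C10), and ring B is the cyclohexene of the cycloaddition itself. C9 and C10 follow from the E enal (C20 cis to CHO), C5 and C8 from the 5E,7Z diene (C4 outside, C17 inside, hence trans across ring B and an 8α-methyl group), the trans fusion from the endo position of the aluminium-bound formyl group, and the absolute sense from C3, whose benzyloxy group stays equatorial in the chair tether. The step needs endo over exo selectivity: either mode must place one C10 substituent syn-axial to a C4 methyl, and the endo mode puts the small C20 methyl there whereas the exo mode would put C9 with its complexed formyl group there, which adds to the secondary-orbital preference. The step also needs the Z geometry to survive: the low temperature excludes the 1,5-hydrogen shift open to Z dienes, and Me2AlCl destroys adventitious protic acid that could isomerise the diene.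

**Step 10**
Reactants: 14 3β-benzyloxy-8βH,9αH-drim-6-en-11-al
Product: 15 3β-hydroxy-8βH,9αH-driman-11-al
Conditions: H2 (4 atm), Pd(OH)2/C, EtOAc, rt
Reagents that add atoms: none
Why: Heterogeneous catalytic hydrogenation saturates the cis-disubstituted helper alkene C6=C7 and hydrogenolyses the benzyl ether in the same operation without creating a stereocentre, and the raised hydrogen pressure should keep double-bond migration toward C5 or C8 from competing.

**Step 11**
Reactants: 15 3β-hydroxy-8βH,9αH-driman-11-al
Product: 17 3β,9α-dihydroxy-8βH-driman-11-al, via dipotassium enolate-alkoxide 16 (not isolated)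
Conditions: KN(SiMe3)2 (2.2 equiv), THF, −78 °C; then 3-phenyl-2-(phenylsulfonyl)oxaziridine, −78 °C
Reagents that add atoms: potassium bis(trimethylsilyl)amide (potassium stays only in 16), C[Si](C)(C)[N-][Si](C)(C)C.[K+]; 3-phenyl-2-(phenylsulfonyl)oxaziridine, O=S(=O)(c1ccccc1)N1OC1c1ccccc1
Why: In the Davis enolate hydroxylation the exocyclic C9=C11 enolate should be attacked on its α face, opposite the adjacent axial C10 methyl, as is general for drimane-type 11-aldehydes, which gives the 9α-OH and leaves the formyl group β.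

**Step 12**
Reactants: 17 3β,9α-dihydroxy-8βH-driman-11-al
Product: 18 13,14,15,16-tetranorlabd-11-ene-3β,9α-diol
Conditions: MePPh3Br, KOt-Bu (excess), THF, 0 °C to rt
Reagents that add atoms: methyltriphenylphosphonium bromide, C[P+](c1ccccc1)(c1ccccc1)c1ccccc1.[Br-]
Why: Wittig methylenation with excess ylide should turn the hindered formyl group into the C11=C12 vinyl group faster than an α-ketol rearrangement can set in, with both hydroxyl groups carried as alkoxides and C9 untouched.

**Step 13**
Reactants: 18 13,14,15,16-tetranorlabd-11-ene-3β,9α-diol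
Product: 19 3β-acetoxy-13,14,15,16-tetranorlabd-11-en-9α-ol
Conditions: Ac2O, pyridine, DMAP (cat.), CH2Cl2, 0 °C to rt
Reagents that add atoms: acetic anhydride, CC(=O)OC(C)=O
Why: In this chemoselective acylation the equatorial secondary 3β-OH is acetylated, whereas the axial tertiary 9α-OH, flanked by C8 and the quaternary C10, should stay free.

**Step 14**
Reactants: 19 3β-acetoxy-13,14,15,16-tetranorlabd-11-en-9α-ol; 20 4-bromofuran-2(5H)-one
Product: 22 3β-acetoxy-9α-hydroxylabd-13-en-15,16-olide, (3S,5S,8R,9R,10S), side chain on C4 of a furan-2(5H)-one, via B-alkyl-9-BBN borane 21 (not isolated)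
Conditions: 9-BBN-H, THF, rt to 50 °C; then 20, PdCl2(dppf) (cat.), AsPh3, Cs2CO3, DMF/THF/H2O, rt
Reagents that add atoms: 9-borabicyclo[3.3.1]nonane (boron stays only in 21), [H]B1C2CCCC1CCC2
Why: Anti-Markovnikov hydroboration places boron on C12 (the hindered carbinol and the acetate react far more slowly), and the B-alkyl Suzuki–Miyaura coupling with the β-bromobutenolide, a vinylogous acyl bromide that adds readily to zerovalent palladium, forms C12–C13 without touching any stereocentre.

**Compound list**
1 | pent-4-yn-1-ol | C#CCCCO | starting material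
2 | pent-4-ynal | C#CCCC=O | intermediate
3 | 1-methoxy-2-methyl-1-(trimethylsilyloxy)prop-1-ene | COC(O[Si](C)(C)C)=C(C)C | starting material
4 | methyl (3S)-3-hydroxy-2,2-dimethylhept-6-ynoate | COC(=O)C(C)(C)[C@@H](O)CCC#C | intermediate
5 | methyl (3S)-3-(benzyloxy)-2,2-dimethylhept-6-ynoate | COC(=O)C(C)(C)[C@@H](OCc1ccccc1)CCC#C | intermediate
6 | (3S)-3-(benzyloxy)-2,2-dimethylhept-6-ynal | O=CC(C)(C)[C@@H](OCc1ccccc1)CCC#C | intermediate
7 | benzyl (1E,4S)-1-iodo-3,3-dimethyloct-1-en-7-yn-4-yl ether | I/C=C/C(C)(C)[C@@H](OCc1ccccc1)CCC#C | intermediate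
8 | (Z)-prop-1-en-1-ylboronic acid | C/C=C\B(O)O | starting material
9 | (5S,7E,9Z)-5-(benzyloxy)-6,6-dimethylundeca-7,9-dien-1-yne | C/C=C\C=C\C(C)(C)[C@@H](OCc1ccccc1)CCC#C | intermediate
10 | dimethyl[(1E,5S,7E,9Z)-5-(benzyloxy)-2,6,6-trimethylundeca-1,7,9-trien-1-yl]alane (not isolated) | C[Al](C)/C=C(\C)CC[C@H](OCc1ccccc1)C(C)(C)/C=C/C=C\C | intermediate
11 | lithium butyl(dimethyl)[(1E,5S,7E,9Z)-5-(benzyloxy)-2,6,6-trimethylundeca-1,7,9-trien-1-yl]alanate (not isolated) | [Li+].CCCC[Al-](C)(C)/C=C(\C)CC[C@H](OCc1ccccc1)C(C)(C)/C=C/C=C\C | intermediate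
12 | (2E,6S,8E,10Z)-6-(benzyloxy)-3,7,7-trimethyldodeca-2,8,10-trien-1-ol | OC/C=C(\C)CC[C@H](OCc1ccccc1)C(C)(C)/C=C/C=C\C | intermediate
13 | (2E,6S,8E,10Z)-6-(benzyloxy)-3,7,7-trimethyldodeca-2,8,10-trienal | O=C/C=C(\C)CC[C@H](OCc1ccccc1)C(C)(C)/C=C/C=C\C | intermediate
14 | 3β-benzyloxy-8βH,9αH-drim-6-en-11-al (5α-H, 10β-CH3, 8α-CH3, 9β-CHO) | C(c3ccccc3)O[C@H]1CC[C@@]2(C)[C@@H](C=C[C@@H](C)[C@@H]2C=O)C1(C)C | intermediate
15 | 3β-hydroxy-8βH,9αH-driman-11-al | O[C@H]1CC[C@@]2(C)[C@@H](CC[C@@H](C)[C@@H]2C=O)C1(C)C | intermediate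
16 | dipotassium C9=C11 enolate and C3 alkoxide of 15, enolate geometry open (not isolated) | [K+].[K+].[O-][C@H]1CC[C@@]2(C)[C@@H](CC[C@@H](C)C2=C[O-])C1(C)C | intermediate
17 | 3β,9α-dihydroxy-8βH-driman-11-al | O[C@H]1CC[C@@]2(C)[C@@H](CC[C@@H](C)[C@]2(O)C=O)C1(C)C | intermediate
18 | 13,14,15,16-tetranorlabd-11-ene-3β,9α-diol | O[C@H]1CC[C@@]2(C)[C@@H](CC[C@@H](C)[C@]2(O)C=C)C1(C)C | intermediate
19 | 3β-acetoxy-13,14,15,16-tetranorlabd-11-en-9α-ol | CC(=O)O[C@H]1CC[C@@]2(C)[C@@H](CC[C@@H](C)[C@]2(O)C=C)C1(C)C | intermediate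
20 | 4-bromofuran-2(5H)-one | O=C1C=C(Br)CO1 | starting material
21 | 3β-acetoxy-12-(9-borabicyclo[3.3.1]nonan-9-yl)-13,14,15,16-tetranorlabdan-9α-ol (not isolated) | CC(=O)O[C@H]1CC[C@@]2(C)[C@@H](CC[C@@H](C)[C@]2(O)CCB3C4CCCC3CCC4)C1(C)C | intermediate
22 | 3β-acetoxy-9α-hydroxylabd-13-en-15,16-olide, (3S,5S,8R,9R,10S) | CC(=O)O[C@H]1CC[C@@]2(C)[C@@H](CC[C@@H](C)[C@]2(O)CCC2=CC(=O)OC2)C1(C)C | target

Total step count: 14. Longest linear sequence: 14 steps (from 1).

**Steps most likely to fail**

Step 9. The cycloaddition joins a neopentylic diene terminus to a carbon that becomes quaternary, and it uses a Z-terminated diene. It may therefore be slower than Z-to-E isomerisation of the diene, or it may leak into the exo mode. The fallback sets out from 13 and comes back at 14, and it changes the dienophile from a Lewis acid complex to a cation. Compound 13 is acetalised under aprotic conditions (TMSOCH2CH2OTMS, cat. TMSOTf, CH2Cl2, −78 °C) to the trienal 1,3-dioxolane F1. A further charge of TMSOTf at −78 °C opens the acetal to a vinyl oxocarbenium ion, a much stronger dienophile. This ion undergoes the ionic Diels–Alder reaction through the same endo chair array and recloses to the octalin 1,3-dioxolane F2. PPTS in wet acetone then frees aldehyde 14.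

Step 11. Hard enolisation of the doubly flanked C9–H may stay incomplete, and the potassium enolate may be lost by addition to the sulfonimine that the oxidant leaves behind. The fallback sets out from 15 and comes back at 17, and it uses soft enolisation followed by a Rubottom oxidation. TESOTf and Et3N (CH2Cl2, 0 °C) silylate the C3 hydroxyl and convert the aldehyde into the bis(triethylsilyl) enol ether F3. mCPBA with NaHCO3 (CH2Cl2, −20 °C) epoxidises the electron-rich C9=C11 bond from the α face, and silyl migration gives the 3β,9α-bis(triethylsilyloxy) aldehyde F4. HF·pyridine in THF removes both silyl groups to give 17.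

Step 14. Aqueous base may destroy the bromobutenolide by addition–elimination or lactone opening faster than the hindered alkylborane transmetalates. The fallback sets out from 21 and comes back at 22, and it makes the butenolide by oxidation of a furan instead of coupling it preformed. Borane 21 is coupled with the base-stable 3-bromofuran (Pd(OAc)2, SPhos, K3PO4, THF/H2O, 60 °C) to the 3-alkylfuran 3β-acetoxy-15,16-epoxylabda-13(16),14-dien-9α-ol F5. Singlet oxygen in the presence of a hindered base (O2, rose bengal, hν, i-Pr2NEt, CH2Cl2, −78 °C) gives the β-substituted γ-hydroxybutenolide 3β-acetoxy-9α,16-dihydroxylabd-13-en-15,16-olide F6, because the base removes the less hindered endoperoxide proton at C15. NaBH4 in MeOH at 0 °C reduces the masked C16 aldehyde, and relactonisation gives 22.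

**Further compounds**
F1 | step 9 | 2-[(1E,5S,7E,9Z)-5-(benzyloxy)-2,6,6-trimethylundeca-1,7,9-trien-1-yl]-1,3-dioxolane | C1COC(O1)/C=C(\C)CC[C@H](OCc2ccccc2)C(C)(C)/C=C/C=C\C
F2 | step 9 | 1,3-dioxolane (ethylene acetal) of 14 | C(c3ccccc3)O[C@H]1CC[C@@]2(C)[C@@H](C=C[C@@H](C)[C@@H]2C4OCCO4)C1(C)C
F3 | step 11 | 3β-(triethylsilyloxy)-8βH-drim-9(11)-en-11-yl triethylsilyl ether (enol ether geometry open) | CC[Si](CC)(CC)O[C@H]1CC[C@@]2(C)[C@@H](CC[C@@H](C)C2=CO[Si](CC)(CC)CC)C1(C)C
F4 | step 11 | 3β,9α-bis(triethylsilyloxy)-8βH-driman-11-al | CC[Si](CC)(CC)O[C@H]1CC[C@@]2(C)[C@@H](CC[C@@H](C)[C@]2(O[Si](CC)(CC)CC)C=O)C1(C)C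
F5 | step 14 | 3β-acetoxy-15,16-epoxylabda-13(16),14-dien-9α-ol | CC(=O)O[C@H]1CC[C@@]2(C)[C@@H](CC[C@@H](C)[C@]2(O)CCc2ccoc2)C1(C)C
F6 | step 14 | 3β-acetoxy-9α,16-dihydroxylabd-13-en-15,16-olide (C16 epimers) | CC(=O)O[C@H]1CC[C@@]2(C)[C@@H](CC[C@@H](C)[C@]2(O)CCC2=CC(=O)OC2O)C1(C)C
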